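The data come from a simulation from invented constants, and the scatter is random.

The noon run cannot have spent its missing substrate on partner. At 8.00 min, its first product and bis adduct leave 10.4 mM of substrate unaccounted for, yet those two products leave 1.40 mM of partner free. So substrate also goes by a path without partner.

| flask | substrate | partner | remark | time |
|---|---|---|---|---|
| midnight | 20 mM | 22 mM | run made earlier |  |
| noon | 20 mM | 15 mM | run made earlier |  |
| summer | 20 mM | 33 mM | run made earlier |  |
| alder | 20 mM | 22.0 mM (fed, over 80 s) | all else is in the flask from the start; the feed brings no volume worth counting | 8.0 min |
| ash | 20 mM | 22.0 mM | everything together at the start | 8.0 min |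
| birch | 20 mM | 22.0 mM (fed, over 5.0 min) | all else is in the flask from the start; the feed brings no volume worth counting | 8.0 min |
| maple | 20 mM (fed, over 5.0 min) | 22.0 mM | all else is in the flask from the start; the feed brings no volume worth counting | 8.0 min |

| run | time / min | first product / % | bis adduct / % |
|---|---|---|---|
| midnight | 2.00 | 30.6 | 27.3 |
| midnight | 4.00 | 26.0 | 31.0 |
| midnight | 6.00 | 24.8 | 31.5 |
| midnight | 8.00 | 25.5 | 32.5 |
| noon | 0.667 | 33.1 | 8.4 |
| noon | 1.33 | 32.0 | 13.6 |
| noon | 3.00 | 29.6 | 17.6 |
| noon | 8.00 | 28.0 | 20.0 |
| summer | 1.00 | 31.3 | 34.4 |
| summer | 3.00 | 16.7 | 42.4 |
| summer | 5.00 | 14.1 | 43.8 |
| summer | 8.00 | 13.2 | 44.1 |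

(standard deviation of a reading: 0.3 percentage points)

1. the flask that comes out highest in share of first product in first product plus bis adduct, or "all alike" when all lie within 1.5 percentage points (alder / ash / birch / maple / all alike)
2. share of first product in first product plus bis adduct at the end, alder
3. share of first product in first product plus bis adduct at the end, ash
4. share of first product in first product plus bis adduct at the end, birch
5. share of first product in first product plus bis adduct at the end, maple

- the earlier runs were read with a standard deviation of 0.3 percentage points

Let the diversion ratio d be the substrate lost by that path per substrate captured by partner. If the loss runs one order higher in substrate than the capture, d = q[substrate]/[partner]: time drops out, and q is a selectivity factor. Missing over found substrate, times the charged [partner]/[substrate], gives the diversion constant q, 0.797, from midnight. Noon gives 0.812, but summer stands higher at 1.23.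

For slow addition to win, substrate would have to outlast the feed. But noon holds 86.5% of its final two products by 0.667 min, which is 13.3% of 5.0 min. Taking that time as substrate's life, birch has received 2.93 mM of partner and alder 11.0 mM. My reckoning gives d of 0.724 in ash, 1.45 in alder and 5.43 in birch. Partner per captured substrate is then 1.90, 2.69 and 7.07. Two partner carry one substrate to bis adduct, so alder and birch should lose their first product and fall far below ash, which repeats midnight at 44.0%. Maple starts at d = 0.0966, lower than in the other three flasks, but that is a starting value, so this reckoning gives no rank for maple.

The forecast named ash, with alder 34%, ash 44%, birch 22% and maple 30%, on the view of “partner self-loss or partner-driven deactivation”.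

The flasks give alder 6.51%, ash 43.2%, birch 3.31% and maple 48.3%, so maple comes highest.

    substrate + partner → first product + released group (k = 3.30 /M/s)
    partner + first product → bis adduct + released group (k = 1.20 /M/s)
    partner + bis adduct → triple product + released group (k = 0.340 /M/s)
    partner + triple product → tetra adduct + released group (k = 5.40 /M/s)
    2 substrate → self-condensation product (k = 1.70 /M/s)

At 8.00 min, birch holds 80.5% of its substrate as self-condensation product, a diversion ratio of 4.13 against the 5.43 reckoned. The neighbour of birch charged with 8.0 mM of substrate takes the same feed, so the constant gives d = 2.17. That flask holds 61.9% as self-condensation product, a ratio of 1.62, and ends with a share of 1.99%.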